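**Retrosynthetic overview**

1. Target 25 is epioritin-(4β→6)-oritin-4α-ol (upper unit: rings A benzo, B aryl, C pyran; lower unit: rings D benzo, E aryl, F pyran); it comes from the protected dimer 23 by ester methanolysis and hydrogenolysis.
2. 23 is cut twice in ring C, at C2–C3 and at C4–C6(D): in one flask the O,S-acetal 11 closes ring C through the C2–C3 bond (Prins), the C3 benzoate holds the C4 cation as an acyloxonium ion, and C6 of ring D of the lower unit 20 arylates C4.
3. Enabling feature: in ring A, O1 (on C8a) and the 7-oxygen are ortho and para to C4a, so a cation at C4 is strongly stabilised and an alkene on C4a reacts through C3; C3 carries an oxygen that can travel as a participating ester; C6 of ring D is para to its own ring oxygen.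
4. 11 comes from 2,3,4-trihydroxybenzaldehyde (alkyne, Z-selective Ru addition of PhCO2H) and an α-chloro sulfide; 20 comes from 2',3',4'-trihydroxyacetophenone and 4-(benzyloxy)benzaldehyde (chalcone, Juliá–Colonna epoxide, ring F by O1–C2 closure, C4 reduction).
5. Ring order: F (step 12), then C (step 15); rings A, B, D and E are bought.

Key step: step 15

Remark on the chemistry: which antipode of the chiral acid in step 15 leads to the (2R,3R) upper unit cannot be assigned in advance and is to be fixed in a pilot run.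

**Route**

Step 1
Reactants: 1 2,3,4-trihydroxybenzaldehyde
Product: 2 3,4-bis(benzyloxy)-2-hydroxybenzaldehyde
Conditions: BnBr (2.05 equiv), K2CO3, DMF, rt
Reagents that add atoms: benzyl bromide BrCc1ccccc1
Why: Williamson etherification; the 2-hydroxyl is hydrogen-bonded to the formyl group and the least nucleophilic, so two equivalents of benzyl bromide should take the 4- and 3-hydroxyls only.

Step 2
Reactants: 2 3,4-bis(benzyloxy)-2-hydroxybenzaldehyde
Product: 3 3,4-bis(benzyloxy)-2-[(triisopropylsilyl)oxy]benzaldehyde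
Conditions: TIPSOTf, 2,6-lutidine, CH2Cl2, 0 °C
Reagents that add atoms: triisopropylsilyl trifluoromethanesulfonate CC(C)[Si](C(C)C)(C(C)C)OS(=O)(=O)C(F)(F)F
Why: Silylation with the reactive triflate masks the hindered phenol, which would otherwise cyclise onto the alkyne (benzofuran) in steps 3 and 4.

Step 3
Reactants: 3 3,4-bis(benzyloxy)-2-[(triisopropylsilyl)oxy]benzaldehyde
Product: 4 [2,3-bis(benzyloxy)-6-ethynylphenoxy]triisopropylsilane
Conditions: TMSCHN2, LDA, THF, −78 °C → rt
Reagents that add atoms: (trimethylsilyl)diazomethane C[Si](C)(C)C=[N+]=[N-]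
Why: Colvin homologation: the lithiated diazomethane adds to the aldehyde, and Peterson elimination with loss of N2 gives an alkylidene carbene that rearranges to the terminal alkyne under aprotic conditions that spare the aryl silyl ether.

Step 4
Reactants: 4 [2,3-bis(benzyloxy)-6-ethynylphenoxy]triisopropylsilane
Product: 5 (Z)-2-{3,4-bis(benzyloxy)-2-[(triisopropylsilyl)oxy]phenyl}ethenyl benzoate
Conditions: PhCO2H, Ru(η3-CH2CMeCH2)2(Ph2P(CH2)4PPh2) (2 mol%), toluene, 65 °C
Reagents that add atoms: benzoic acid OC(=O)c1ccccc1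
Why: Ruthenium-catalysed anti-Markovnikov hydro-oxycarbonylation of a terminal alkyne through a ruthenium vinylidene is known to give the Z enol ester, and this geometry later sets C2 and C3 cis.

Step 5
Reactants: 5 (Z)-2-{3,4-bis(benzyloxy)-2-[(triisopropylsilyl)oxy]phenyl}ethenyl benzoate
Product: 6 (Z)-2-[3,4-bis(benzyloxy)-2-hydroxyphenyl]ethenyl benzoate
Conditions: HF·pyridine, pyridine, THF, 0 °C
Reagents that add atoms: none
Why: Fluoride cleaves the aryl silyl ether under acidic buffering, so no phenoxide forms that could take the benzoyl group from the neighbouring enol ester.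

Step 6
Reactants: 7 1-(benzyloxy)-4-(chloromethyl)benzene; 8 benzenethiol
Product: 9 1-(benzyloxy)-4-[(phenylsulfanyl)methyl]benzene
Conditions: K2CO3, DMF, rt
Reagents that add atoms: none
Why: SN2 displacement of the benzylic chloride by the thiolate.

Step 7
Reactants: 9 1-(benzyloxy)-4-[(phenylsulfanyl)methyl]benzene; 6 (Z)-2-[3,4-bis(benzyloxy)-2-hydroxyphenyl]ethenyl benzoate
Product: 11 (Z)-2-[3,4-bis(benzyloxy)-2-{[4-(benzyloxy)phenyl](phenylsulfanyl)methoxy}phenyl]ethenyl benzoate, via α-chloro sulfide 10 (not isolated)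
Conditions: NCS, CH2Cl2, 0 °C; then 6, iPr2NEt, −40 → 0 °C
Reagents that add atoms: none
Why: Pummerer-type α-chlorination of the benzyl sulfide and SN1-like O-alkylation of the phenol by the reactive α-chloro sulfide give the O,S-acetal, whose racemic acetal carbon is of no consequence because it becomes planar in step 15.

Step 8
Reactants: 12 1-(2,3,4-trihydroxyphenyl)ethanone
Product: 13 1-[3,4-bis(benzyloxy)-2-hydroxyphenyl]ethanone
Conditions: BnBr (2.05 equiv), K2CO3, DMF, rt
Reagents that add atoms: benzyl bromide BrCc1ccccc1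
Why: Williamson etherification; the 2-hydroxyl chelated to the acetyl group should stay free, as in step 1.

Step 9
Reactants: 13 1-[3,4-bis(benzyloxy)-2-hydroxyphenyl]ethanone
Product: 14 1-[3,4-bis(benzyloxy)-2-(methoxymethoxy)phenyl]ethanone
Conditions: MOMCl, iPr2NEt, CH2Cl2, 0 °C → reflux
Reagents that add atoms: chloromethyl methyl ether COCCl
Why: Acetal protection of the phenol prevents flavanone formation in step 10 and phenoxide deactivation of the enone in step 11.

Step 10
Reactants: 14 1-[3,4-bis(benzyloxy)-2-(methoxymethoxy)phenyl]ethanone; 15 4-(benzyloxy)benzaldehyde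
Product: 16 (E)-1-[3,4-bis(benzyloxy)-2-(methoxymethoxy)phenyl]-3-[4-(benzyloxy)phenyl]prop-2-en-1-one
Conditions: KOH, EtOH/THF, rt
Reagents that add atoms: none
Why: Claisen–Schmidt condensation; E1cB dehydration of the aldol gives the E enone.

Step 11
Reactants: 16 (E)-1-[3,4-bis(benzyloxy)-2-(methoxymethoxy)phenyl]-3-[4-(benzyloxy)phenyl]prop-2-en-1-one
Product: 17 {(2R,3S)-3-[4-(benzyloxy)phenyl]oxiran-2-yl}[3,4-bis(benzyloxy)-2-(methoxymethoxy)phenyl]methanone
Conditions: poly-L-leucine, urea–H2O2, DBU, THF, rt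
Reagents that add atoms: urea–hydrogen peroxide NC(N)=O.OO
Why: Juliá–Colonna epoxidation; the hydroperoxide adds to the enone held by the helical poly-L-leucine, which is known to give the (2R,3S)-epoxide of chalcones and so sets C3 of the future ring F.

Step 12
Reactants: 17 {(2R,3S)-3-[4-(benzyloxy)phenyl]oxiran-2-yl}[3,4-bis(benzyloxy)-2-(methoxymethoxy)phenyl]methanone
Product: 18 (2R,3R)-7,8-bis(benzyloxy)-2-[4-(benzyloxy)phenyl]-3-hydroxy-2,3-dihydro-4H-chromen-4-one
Conditions: conc. HCl, MeOH/THF, 50 °C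
Reagents that add atoms: none
Why: Acid removes the MOM group and the phenol opens the epoxide at the benzylic carbon (6-endo, with inversion or through the benzylic cation), the retained C3 centre steering the aryl group trans, as in the classical dihydroflavonol synthesis from chalcone epoxides.

Step 13
Reactants: 18 (2R,3R)-7,8-bis(benzyloxy)-2-[4-(benzyloxy)phenyl]-3-hydroxy-2,3-dihydro-4H-chromen-4-one
Product: 19 (2R,3S,4R)-7,8-bis(benzyloxy)-2-[4-(benzyloxy)phenyl]chromane-3,4-diol
Conditions: NaBH4, MeOH/THF, 0 °C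
Reagents that add atoms: none
Why: Hydride adds axially to the C4 carbonyl of the half-chair with equatorial 2-aryl and 3-hydroxyl groups and should give the equatorial 4-alcohol trans to the 3-hydroxyl, the known outcome for 2,3-trans-dihydroflavonols.

Step 14
Reactants: 19 (2R,3S,4R)-7,8-bis(benzyloxy)-2-[4-(benzyloxy)phenyl]chromane-3,4-diol
Product: 20 (2R,3R,4R)-7,8-bis(benzyloxy)-2-[4-(benzyloxy)phenyl]chromane-3,4-diyl diacetate
Conditions: Ac2O, pyridine, DMAP, CH2Cl2, rt
Reagents that add atoms: acetic anhydride CC(=O)OC(C)=O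
Why: Acylation of both secondary alcohols removes competing O-nucleophiles for step 15 (the geometry is unchanged; only the CIP label at C3 changes).

Step 15
Reactants: 11 (Z)-2-[3,4-bis(benzyloxy)-2-{[4-(benzyloxy)phenyl](phenylsulfanyl)methoxy}phenyl]ethenyl benzoate; 20 (2R,3R,4R)-7,8-bis(benzyloxy)-2-[4-(benzyloxy)phenyl]chromane-3,4-diyl diacetate
Product: 23 protected dimer (upper unit 2,3-cis-3,4-trans 3-O-benzoate; lower unit 3,4-di-O-acetate; six benzyl ethers), via aryl oxocarbenium ion 21 (not isolated), via acyloxonium ion 22 (not isolated)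
Conditions: 20 (1.2 equiv), Ag2CO3 (1.0 equiv), IDPi acid (chiral N-triflyl imidodiphosphorimidate, 10 mol%, used as whichever enantiomer leads to the (2R,3R) upper unit of 23), 4 Å MS, PhMe/CH2Cl2, −40 → −10 °C, dark
Reagents that add atoms: none
Why: Proposed new method: the chiral salt of monovalent silver formed from Ag2CO3 and the IDPi acid removes benzenethiolate from 11, both acetal epimers merge in the planar (E)-aryl-oxocarbenium ion 21 paired with the chiral anion, and the (Z)-enol benzoate closes ring C in the 6-endo-trig mode through its oxygen-bearing carbon (Prins cyclisation, C2–C3 bond), the resulting benzylic cation at C4 being para to the 7-benzyloxy group and ortho to O1. The closest known reactions are IDPi-controlled asymmetric Prins cyclisations of oxocarbenium ions, chiral-anion phase-transfer ionisations driven by Ag2CO3 and the silver-promoted arylation of 4-sulfanylflavan-3-ols by flavan nucleophiles; new are the enol ester as the alkene partner and the merger of the three events. C2 and C3 arise together in a half-chair transition state with the 4-benzyloxyphenyl group pseudo-equatorial and the Z-placed benzoyloxy group axial, which fixes 2,3-cis, while the face of 21 that is attacked, and hence the absolute (2R,3R) sense, rests on the chiral anion and is the least secured element. The C4 cation is held by the benzoate carbonyl as the cis-fused acyloxonium ion 22, so C6 of 20 can enter only from the opposite face and the new aryl group comes out trans to the C3 oxygen (4β). The step needs attack through C3 and not C4 of the alkene (secured by the 7-oxygen, which makes the 6-endo cation far better than the unconjugated acyloxy cation of a 5-exo closure), ring closure before arylation (intramolecular, so faster than capture of 21 by 20) and C6 over C5 in ring D (C6 is para to the ring oxygen and ortho to the 7-benzyloxy group, C5 is peri to the 4-acetoxy group). Ag2CO3 takes up the proton of the Friedel–Crafts step, which keeps the ionisable 4-acetoxy group of 20 away from free acid, and a diastereomer from imperfect facial control should be separable because 20 is enantiopure.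

Step 16
Reactants: 23 protected dimer
Product: 24 (2R,3S,4R)-7,8-bis(benzyloxy)-2-[4-(benzyloxy)phenyl]-6-{(2R,3R,4R)-7,8-bis(benzyloxy)-2-[4-(benzyloxy)phenyl]-3-hydroxychroman-4-yl}chromane-3,4-diol
Conditions: K2CO3 (cat.), MeOH/THF, rt → 40 °C
Reagents that add atoms: none
Why: Base-catalysed transesterification removes the benzoate and both acetates while the benzyl ethers keep the phenols from forming quinone methides.

Step 17
Reactants: 24 hexa-O-benzyl triol
Product: 25 (2R,3S,4R)-2-(4-hydroxyphenyl)-6-[(2R,3R,4S)-3,7,8-trihydroxy-2-(4-hydroxyphenyl)chroman-4-yl]chromane-3,4,7,8-tetrol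
Conditions: H2 (1 atm), Pd(OH)2/C, THF/MeOH, rt
Reagents that add atoms: none
Why: Hydrogenolysis of the six benzyl ethers under neutral conditions, as practised for benzylated proanthocyanidins; no stereocenter is touched (the CIP label at C4 of the upper unit changes from R to S only because the priorities change).

**Compound list**

1 | 2,3,4-trihydroxybenzaldehyde | O=Cc1ccc(O)c(O)c1O | starting material
2 | 3,4-bis(benzyloxy)-2-hydroxybenzaldehyde | O=Cc1ccc(OCc2ccccc2)c(OCc2ccccc2)c1O | intermediate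
3 | 3,4-bis(benzyloxy)-2-[(triisopropylsilyl)oxy]benzaldehyde | O=Cc1ccc(OCc2ccccc2)c(OCc2ccccc2)c1O[Si](C(C)C)(C(C)C)C(C)C | intermediate
4 | [2,3-bis(benzyloxy)-6-ethynylphenoxy]triisopropylsilane | C#Cc1ccc(OCc2ccccc2)c(OCc2ccccc2)c1O[Si](C(C)C)(C(C)C)C(C)C | intermediate
5 | (Z)-2-{3,4-bis(benzyloxy)-2-[(triisopropylsilyl)oxy]phenyl}ethenyl benzoate | O=C(O/C=C\c1ccc(OCc2ccccc2)c(OCc2ccccc2)c1O[Si](C(C)C)(C(C)C)C(C)C)c1ccccc1 | intermediate
6 | (Z)-2-[3,4-bis(benzyloxy)-2-hydroxyphenyl]ethenyl benzoate | O=C(O/C=C\c1ccc(OCc2ccccc2)c(OCc2ccccc2)c1O)c1ccccc1 | intermediate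
7 | 1-(benzyloxy)-4-(chloromethyl)benzene | ClCc1ccc(OCc2ccccc2)cc1 | starting material
8 | benzenethiol | Sc1ccccc1 | starting material
9 | 1-(benzyloxy)-4-[(phenylsulfanyl)methyl]benzene | c1ccc(SCc2ccc(OCc3ccccc3)cc2)cc1 | intermediate
10 | 1-(benzyloxy)-4-[chloro(phenylsulfanyl)methyl]benzene (racemic, not isolated) | ClC(Sc1ccccc1)c1ccc(OCc2ccccc2)cc1 | intermediate
11 | (Z)-2-[3,4-bis(benzyloxy)-2-{[4-(benzyloxy)phenyl](phenylsulfanyl)methoxy}phenyl]ethenyl benzoate (racemic at the acetal carbon) | O=C(O/C=C\c1ccc(OCc2ccccc2)c(OCc2ccccc2)c1OC(Sc1ccccc1)c1ccc(OCc2ccccc2)cc1)c1ccccc1 | intermediate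
12 | 1-(2,3,4-trihydroxyphenyl)ethanone | CC(=O)c1ccc(O)c(O)c1O | starting material
13 | 1-[3,4-bis(benzyloxy)-2-hydroxyphenyl]ethanone | CC(=O)c1ccc(OCc2ccccc2)c(OCc2ccccc2)c1O | intermediate
14 | 1-[3,4-bis(benzyloxy)-2-(methoxymethoxy)phenyl]ethanone | CC(=O)c1ccc(OCc2ccccc2)c(OCc2ccccc2)c1OCOC | intermediate
15 | 4-(benzyloxy)benzaldehyde | O=Cc1ccc(OCc2ccccc2)cc1 | starting material
16 | (E)-1-[3,4-bis(benzyloxy)-2-(methoxymethoxy)phenyl]-3-[4-(benzyloxy)phenyl]prop-2-en-1-one | COCOc1c(C(=O)/C=C/c2ccc(OCc3ccccc3)cc2)ccc(OCc2ccccc2)c1OCc1ccccc1 | intermediate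
17 | {(2R,3S)-3-[4-(benzyloxy)phenyl]oxiran-2-yl}[3,4-bis(benzyloxy)-2-(methoxymethoxy)phenyl]methanone | O=C(c1ccc(OCc2ccccc2)c(OCc2ccccc2)c1OCOC)[C@@H]1O[C@H]1c1ccc(OCc2ccccc2)cc1 | intermediate
18 | (2R,3R)-7,8-bis(benzyloxy)-2-[4-(benzyloxy)phenyl]-3-hydroxy-2,3-dihydro-4H-chromen-4-one | c1cc2c(c(OCc3ccccc3)c1OCc1ccccc1)O[C@H](c1ccc(OCc3ccccc3)cc1)[C@@H](O)C2=O | intermediate
19 | (2R,3S,4R)-7,8-bis(benzyloxy)-2-[4-(benzyloxy)phenyl]chromane-3,4-diol (2,3-trans-3,4-trans) | c1cc2c(c(OCc3ccccc3)c1OCc1ccccc1)O[C@H](c1ccc(OCc3ccccc3)cc1)[C@@H](O)[C@@H]2O | intermediate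
20 | (2R,3R,4R)-7,8-bis(benzyloxy)-2-[4-(benzyloxy)phenyl]chromane-3,4-diyl diacetate (2,3-trans-3,4-trans) | c1cc2c(c(OCc3ccccc3)c1OCc1ccccc1)O[C@H](c1ccc(OCc3ccccc3)cc1)[C@@H](OC(C)=O)[C@@H]2OC(C)=O | intermediate
21 | (E)-aryl oxocarbenium ion from 11, ion pair with the IDPi anion (not isolated) | O=C(O/C=C\c1ccc(OCc2ccccc2)c(OCc2ccccc2)c1/[O+]=C/c1ccc(OCc2ccccc2)cc1)c1ccccc1 | intermediate
22 | cis-fused 2-phenyl-1,3-dioxolan-2-ylium ion across C3–C4 of the (2R,3S)-flavan, ion pair with the IDPi anion (not isolated) | C(c1ccccc1)Oc1ccc([C@H]2Oc3c(ccc(OCc4ccccc4)c3OCc3ccccc3)[C@H]5[O+]=C(c6ccccc6)O[C@@H]25)cc1 | intermediate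
23 | (2R,3R,4R)-7,8-bis(benzyloxy)-2-[4-(benzyloxy)phenyl]-4-{(2R,3R,4R)-3,4-bis(acetyloxy)-7,8-bis(benzyloxy)-2-[4-(benzyloxy)phenyl]chroman-6-yl}chroman-3-yl benzoate (upper unit 2,3-cis-3,4-trans) | C(c1ccccc1)Oc1ccc([C@H]2Oc3c(ccc(OCc4ccccc4)c3OCc3ccccc3)[C@H](c3cc4c(c(OCc5ccccc5)c3OCc3ccccc3)O[C@H](c3ccc(OCc5ccccc5)cc3)[C@@H](OC(C)=O)[C@@H]4OC(C)=O)[C@H]2OC(=O)c2ccccc2)cc1 | intermediate
24 | (2R,3S,4R)-7,8-bis(benzyloxy)-2-[4-(benzyloxy)phenyl]-6-{(2R,3R,4R)-7,8-bis(benzyloxy)-2-[4-(benzyloxy)phenyl]-3-hydroxychroman-4-yl}chromane-3,4-diol | C(c1ccccc1)Oc1ccc([C@H]2Oc3c(ccc(OCc4ccccc4)c3OCc3ccccc3)[C@H](c3cc4c(c(OCc5ccccc5)c3OCc3ccccc3)O[C@H](c3ccc(OCc5ccccc5)cc3)[C@@H](O)[C@@H]4O)[C@H]2O)cc1 | intermediate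
25 | (2R,3S,4R)-2-(4-hydroxyphenyl)-6-[(2R,3R,4S)-3,7,8-trihydroxy-2-(4-hydroxyphenyl)chroman-4-yl]chromane-3,4,7,8-tetrol | Oc1ccc([C@H]2Oc3c(ccc(O)c3O)[C@H](c3cc4c(c(O)c3O)O[C@H](c3ccc(O)cc3)[C@@H](O)[C@@H]4O)[C@H]2O)cc1 | target

**Step count and risks**

Total step count: 17. Longest linear sequence: 10 steps (12 → 25, steps 8–17).

Steps most likely to fail:

1. Step 15 (Proposed new method). What may go wrong: loss of facial control over the oxocarbenium ion, ring closure through the wrong alkene carbon to a five-membered ring, or hydrolysis of the cationic intermediates before arylation. The fallback gives up the cascade and joins the units by the known thiophilic flavan coupling; it sets out from 19 and comes back at 23. Ionic deoxygenation of 19 at C4 (Et3SiH, TFA, CH2Cl2, −20 °C) should give (2R,3S)-7,8-bis(benzyloxy)-2-[4-(benzyloxy)phenyl]chroman-3-ol F1. Dess–Martin oxidation gives the (2R)-chroman-3-one F2. LiBH(s-Bu)3 (THF, −78 °C) adds hydride anti to the 2-aryl group and gives the 2,3-cis alcohol, (2R,3R)-chroman-3-ol F3. DDQ with 2-ethoxyethanol oxidises C4 to the 4β-(2-ethoxyethoxy) ether F4. BnSH with catalytic BF3·OEt2 exchanges the ether for the 4β-benzylsulfanyl derivative F5, and BzCl/pyridine gives its 3-O-benzoate F6. AgBF4 (THF, 0 °C) then couples F6 with 20 under neutral conditions, the benzoate directing the aryl group trans, to give 23.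

2. Step 7. What may go wrong: transfer of the benzoyl group from the enol oxygen to the liberated phenol of 6 with collapse to a benzofuran, and decay of the α-chloro sulfide before O-alkylation. The fallback installs the acetal before the enol ester; it sets out from 4 and comes back at 11. TBAF (THF, 0 °C) frees 2,3-bis(benzyloxy)-6-ethynylphenol F7, which is alkylated at once with 10 (from 9 and NCS) and iPr2NEt to the alkynyl O,S-acetal F8. The Ru-catalysed anti-Markovnikov addition of benzoic acid (conditions of step 4) then gives 11.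

3. Step 17. What may go wrong: over-reduction, that is hydrogenolytic loss of the benzylic 4-hydroxyl of ring F in competition with debenzylation. The fallback carries that carbon as a ketone through the hydrogenolysis; it sets out from 24 and comes back at 25. MnO2 (CH2Cl2, rt) should oxidise only the benzylic 4-hydroxyl and give the ring F ketone F9. Hydrogenolysis (H2, Pd(OH)2/C) gives the free phenolic ketone F10. NaBH4 (EtOH, 0 °C) then reduces the carbonyl from the axial direction to the 3,4-trans diol 25, as in the known reduction of free dihydroflavonols.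

**Further compounds**

F1 | step 15 | (2R,3S)-7,8-bis(benzyloxy)-2-[4-(benzyloxy)phenyl]chroman-3-ol | c1cc2c(c(OCc3ccccc3)c1OCc1ccccc1)O[C@H](c1ccc(OCc3ccccc3)cc1)[C@@H](O)C2
F2 | step 15 | (2R)-7,8-bis(benzyloxy)-2-[4-(benzyloxy)phenyl]chroman-3-one | c1cc2c(c(OCc3ccccc3)c1OCc1ccccc1)O[C@H](c1ccc(OCc3ccccc3)cc1)C(=O)C2
F3 | step 15 | (2R,3R)-7,8-bis(benzyloxy)-2-[4-(benzyloxy)phenyl]chroman-3-ol (2,3-cis) | c1cc2c(c(OCc3ccccc3)c1OCc1ccccc1)O[C@H](c1ccc(OCc3ccccc3)cc1)[C@H](O)C2
F4 | step 15 | (2R,3R,4S)-7,8-bis(benzyloxy)-2-[4-(benzyloxy)phenyl]-4-(2-ethoxyethoxy)chroman-3-ol (2,3-cis-3,4-trans) | C(c1ccccc1)Oc1ccc([C@H]2Oc3c(ccc(OCc4ccccc4)c3OCc3ccccc3)[C@H](OCCOCC)[C@H]2O)cc1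
F5 | step 15 | (2R,3S,4S)-7,8-bis(benzyloxy)-2-[4-(benzyloxy)phenyl]-4-(benzylsulfanyl)chroman-3-ol (2,3-cis-3,4-trans) | C(c1ccccc1)Oc1ccc([C@H]2Oc3c(ccc(OCc4ccccc4)c3OCc3ccccc3)[C@H](SCc3ccccc3)[C@H]2O)cc1
F6 | step 15 | (2R,3S,4S)-7,8-bis(benzyloxy)-2-[4-(benzyloxy)phenyl]-4-(benzylsulfanyl)chroman-3-yl benzoate (2,3-cis-3,4-trans) | C(c1ccccc1)Oc1ccc([C@H]2Oc3c(ccc(OCc4ccccc4)c3OCc3ccccc3)[C@H](SCc3ccccc3)[C@H]2OC(=O)c2ccccc2)cc1
F7 | step 7 | 2,3-bis(benzyloxy)-6-ethynylphenol | C#Cc1ccc(OCc2ccccc2)c(OCc2ccccc2)c1O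
F8 | step 7 | 1,2-bis(benzyloxy)-3-{[4-(benzyloxy)phenyl](phenylsulfanyl)methoxy}-4-ethynylbenzene (racemic) | C#Cc1ccc(OCc2ccccc2)c(OCc2ccccc2)c1OC(Sc1ccccc1)c1ccc(OCc2ccccc2)cc1
F9 | step 17 | (2R,3R)-7,8-bis(benzyloxy)-2-[4-(benzyloxy)phenyl]-6-{(2R,3R,4R)-7,8-bis(benzyloxy)-2-[4-(benzyloxy)phenyl]-3-hydroxychroman-4-yl}-3-hydroxy-2,3-dihydro-4H-chromen-4-one | C(c1ccccc1)Oc1ccc([C@H]2Oc3c(ccc(OCc4ccccc4)c3OCc3ccccc3)[C@H](c3cc4c(c(OCc5ccccc5)c3OCc3ccccc3)O[C@H](c3ccc(OCc5ccccc5)cc3)[C@@H](O)C4=O)[C@H]2O)cc1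
F10 | step 17 | (2R,3R)-3,7,8-trihydroxy-2-(4-hydroxyphenyl)-6-[(2R,3R,4S)-3,7,8-trihydroxy-2-(4-hydroxyphenyl)chroman-4-yl]-2,3-dihydro-4H-chromen-4-one | Oc1ccc([C@H]2Oc3c(ccc(O)c3O)[C@H](c3cc4c(c(O)c3O)O[C@H](c3ccc(O)cc3)[C@@H](O)C4=O)[C@H]2O)cc1
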